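Retrosynthesis (target numbered as a 2,3-dihydro-1-benzofuran-4,6-dione): cut first the C5–prenyl bond, then together the C3–C3a and O1–C2 bonds of the dihydrofuran, then the carbocycle at C5–C6 (Claisen) and the isobutyryl–CH2 bond, back to a 4-hydroxypyranone.
Forward: Pd-prenylation of the pyranone makes the quaternary carbon that becomes C7; lateral acylation and a pyranone-to-carbocycle Claisen build the six-membered ring (7); a reductive [3+2] annulation with epoxy aldehyde 10 closes the dihydrofuran; C5 is prenylated last.
Enabling feature: C3a lies between the enol-ether carbon C7a (bearing O1) and the C4 carbonyl, so the carbocycle is a cyclic 1,3-dione (vinylogous acid) whose central carbon and one oxygen act as a 1,3-C,O-dinucleophile; the side-chain array C3H2–C2H(O1)–C(OH)Me is a 2,3-epoxy aldehyde one reduction and one ring opening away.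
Stereochemistry: C2 and the carbinol carbon come from the Sharpless epoxide of nerol (C2 by inversion in the ring closure, carbinol untouched); C7 from the chiral ligand in the first Pd allylation; C5 from ligand-reinforced attack anti to the C7 prenyl group.
Key step: step 6

Assumption: β-triketones are drawn as one enol tautomer, and the sense of induction of the Trost ligand in steps 1 and 7 is assigned by analogy and would be fixed by a first experiment (the antipodal ligand reverses it).

Step 1
Reactants: 1 4-hydroxy-3,6-dimethyl-2H-pyran-2-one; 2 3-methylbut-2-en-1-yl acetate (prenyl acetate)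
Product: 3 (3S)-3,6-dimethyl-3-(3-methylbut-2-en-1-yl)-2H-pyran-2,4(3H)-dione
Conditions: Pd2(dba)3·CHCl3 (2.5 mol %), (R,R)-DACH-phenyl Trost ligand (7.5 mol %), Et3N (1.1 equiv), CH2Cl2, 0 °C to rt
Reagents that add atoms: none
Why: Tsuji–Trost allylic alkylation in its asymmetric form: the triethylammonium salt of 1 attacks the unsubstituted terminus of the π-prenyl complex through C3, its only carbon nucleophile (O-prenyl ethers re-ionise on zerovalent palladium and funnel to carbon), and the chiral pocket of the ligand differentiates the two faces of the planar anion so that the quaternary (3S) centre should form, as in the asymmetric prenylation of azlactone enolates.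

Step 2
Reactants: 3 (3S)-3,6-dimethyl-3-(3-methylbut-2-en-1-yl)-2H-pyran-2,4(3H)-dione; 4 N-methoxy-N,2-dimethylpropanamide (Weinreb amide of isobutyric acid)
Product: 5 (3S)-3-methyl-6-(3-methyl-2-oxobutyl)-3-(3-methylbut-2-en-1-yl)-2H-pyran-2,4(3H)-dione
Conditions: LiN(iPr)2 (1.1 equiv), THF, −78 °C; then 4, −78 to −20 °C; aq. NH4Cl
Reagents that add atoms: none
Why: Lateral (vinylogous) metalation followed by Claisen-type C-acylation: with C3 quaternary the 6-methyl group is the only enolisable position of 3, and its lithium dienolate is acylated at the exocyclic carbon by the Weinreb amide, whose chelated tetrahedral adduct stops at the ketone stage, as is known for the dienolates of 6-methyl-1,3-dioxin-4-ones and 6-methylpyranones.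

Step 3
Reactants: 5 (3S)-3-methyl-6-(3-methyl-2-oxobutyl)-3-(3-methylbut-2-en-1-yl)-2H-pyran-2,4(3H)-dione
Product: 7 (6S)-3,5-dihydroxy-6-methyl-6-(3-methylbut-2-en-1-yl)-2-(2-methylpropanoyl)cyclohexa-2,4-dien-1-one, via open-chain triketo methyl ester 6 (not isolated)
Conditions: Mg(OMe)2 (2.5 equiv), MeOH, rt to 60 °C; then 1 M HCl
Reagents that add atoms: none
Why: Pyranone-to-carbocycle rearrangement by ring opening and Claisen (Dieckmann-type) cyclisation: methoxide opens the enol lactone to triketo ester 6, whose magnesium-chelated C6 carbanion acylates the ester carbon to close the six-membered ring (no aldol mode is available), while the non-enolisable quaternary carbon keeps its configuration and becomes C6 of 7.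

Step 4
Reactants: 8 nerol, (2Z)-3,7-dimethylocta-2,6-dien-1-ol
Product: 9 [(2R,3S)-3-methyl-3-(4-methylpent-3-en-1-yl)oxiran-2-yl]methanol
Conditions: Ti(OiPr)4 (5 mol %), D-(−)-diethyl tartrate (7 mol %), t-BuOOH (1.5 equiv), 4 Å molecular sieves, CH2Cl2, −20 °C
Reagents that add atoms: tert-butyl hydroperoxide, CC(C)(C)OO
Why: Sharpless asymmetric epoxidation: the titanium–D-tartrate complex binds the allylic hydroxyl and delivers oxygen to one face of the (Z)-2,3-alkene only, which should give the cis-(2R,3S)-epoxide (the mirror image of the L-tartrate product) and leaves the remote trisubstituted alkene untouched.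

Step 5
Reactants: 9 [(2R,3S)-3-methyl-3-(4-methylpent-3-en-1-yl)oxiran-2-yl]methanol
Product: 10 (2S,3S)-3-methyl-3-(4-methylpent-3-en-1-yl)oxirane-2-carbaldehyde
Conditions: TEMPO (10 mol %), PhI(OAc)2 (1.1 equiv), CH2Cl2, rt
Reagents that add atoms: none
Why: Oxoammonium (TEMPO/PhI(OAc)2) oxidation of the primary alcohol to the aldehyde under nearly neutral conditions, which should leave the acid-sensitive trisubstituted epoxide, its two stereocentres (the α-carbon is an epoxide carbon and does not enolise) and the alkene intact.

Step 6
Reactants: 7 (6S)-3,5-dihydroxy-6-methyl-6-(3-methylbut-2-en-1-yl)-2-(2-methylpropanoyl)cyclohexa-2,4-dien-1-one; 10 (2S,3S)-3-methyl-3-(4-methylpent-3-en-1-yl)oxirane-2-carbaldehyde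
Product: 13 (2S,7S)-4-hydroxy-2-[(2S)-2-hydroxy-6-methylhept-5-en-2-yl]-7-methyl-7-(3-methylbut-2-en-1-yl)-5-(2-methylpropanoyl)-2,3-dihydro-1-benzofuran-6(7H)-one, via alkylidene trione 11 (not isolated), via epoxyalkyl enol 12 (not isolated)
Conditions: L-proline (20 mol %), diethyl 2,6-dimethyl-1,4-dihydropyridine-3,5-dicarboxylate (Hantzsch ester, 1.1 equiv), CH2Cl2, 0 °C to rt; then Et3N (1.5 equiv), rt
Reagents that add atoms: none
Why: Proposed new method: the proline iminium of 10 is attacked by C4 of 7 and loses proline to give the alkylidene trione 11 (Knoevenagel), the dihydropyridine delivers hydride to the exocyclic carbon to give the epoxyalkyl enol 12, and after Et3N is added the C5 enolate oxygen opens the epoxide at its CH carbon. The closest known reaction type is the organocatalytic three-component reductive alkylation of cyclic 1,3-diones with aldehydes and a Hantzsch ester, extended here to an α,β-epoxy aldehyde so that the C-alkylated product is consumed at once by the base-mediated epoxide cycloetherification known for epoxidised C-prenyl 1,3-diones and phenols. The dihydrofuran closes in the 5-exo-tet mode, because an anionic oxygen attacks the secondary epoxide carbon by SN2 rather than the tertiary one (6-endo), which would need acid. The ring stereocentre arises by inversion of the (2R)-epoxide carbon and the carbinol centre is the untouched (3S)-epoxide carbon, so the cis-epoxide from step 4 controls both and gives the (2S) ring carbon next to the (2S) carbinol. The step needs C- rather than O-alkylation, one ring carbon and one of the two oxygens flanking it: a condensation can only take place at carbon, only C4 can lose two hydrogens, and the oxygen on C3 is tied up in the hydrogen-bonded chelate of the isobutyryl group, which leaves the oxygen on C5 to close the ring. Hydride transfer to the quinone-methide-like 11 is expected to outrun Michael addition of a second molecule of 7 and attack of its own carbonyl oxygen on the epoxide, and no reagent present touches the three trisubstituted alkenes.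

Step 7
Reactants: 13 (2S,7S)-4-hydroxy-2-[(2S)-2-hydroxy-6-methylhept-5-en-2-yl]-7-methyl-7-(3-methylbut-2-en-1-yl)-5-(2-methylpropanoyl)-2,3-dihydro-1-benzofuran-6(7H)-one; 2 3-methylbut-2-en-1-yl acetate (prenyl acetate)
Product: 14 (2S,5R,7S)-2-[(2S)-2-hydroxy-6-methylhept-5-en-2-yl]-7-methyl-5,7-bis(3-methylbut-2-en-1-yl)-5-(2-methylpropanoyl)-2,3-dihydro-1-benzofuran-4,6(5H,7H)-dione (target)
Conditions: Pd2(dba)3·CHCl3 (2.5 mol %), (S,S)-DACH-phenyl Trost ligand (7.5 mol %), Et3N (1.1 equiv), CH2Cl2, 0 °C to rt
Reagents that add atoms: none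
Why: Tsuji–Trost C-prenylation: Et3N ionises the β-triketone of 13, whose only carbon nucleophile is C5 (O-prenyl enol ethers re-ionise on zerovalent palladium and funnel to carbon), and the π-prenyl cation is delivered to the face of C5 opposite the C7 prenyl group, a substrate bias reinforced by the chiral ligand, which should set (5R) and complete the target.

Compound list
1 | 4-hydroxy-3,6-dimethyl-2H-pyran-2-one | CC1=CC(O)=C(C)C(=O)O1 | starting material
2 | 3-methylbut-2-en-1-yl acetate (prenyl acetate) | CC(=O)OCC=C(C)C | starting material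
3 | (3S)-3,6-dimethyl-3-(3-methylbut-2-en-1-yl)-2H-pyran-2,4(3H)-dione | CC1=CC(=O)[C@](C)(CC=C(C)C)C(=O)O1 | intermediate
4 | N-methoxy-N,2-dimethylpropanamide | CC(C)C(=O)N(C)OC | starting material
5 | (3S)-3-methyl-6-(3-methyl-2-oxobutyl)-3-(3-methylbut-2-en-1-yl)-2H-pyran-2,4(3H)-dione | CC(C)C(=O)CC1=CC(=O)[C@](C)(CC=C(C)C)C(=O)O1 | intermediate
6 | methyl (2S)-2,8-dimethyl-2-(3-methylbut-2-en-1-yl)-3,5,7-trioxononanoate (present as its magnesium enolate, not isolated) | COC(=O)[C@@](C)(CC=C(C)C)C(=O)CC(=O)CC(=O)C(C)C | intermediate
7 | (6S)-3,5-dihydroxy-6-methyl-6-(3-methylbut-2-en-1-yl)-2-(2-methylpropanoyl)cyclohexa-2,4-dien-1-one | CC(C)C(=O)C1=C(O)C=C(O)[C@](C)(CC=C(C)C)C1=O | intermediate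
8 | nerol, (2Z)-3,7-dimethylocta-2,6-dien-1-ol | CC(C)=CCC/C(C)=C\CO | starting material
9 | [(2R,3S)-3-methyl-3-(4-methylpent-3-en-1-yl)oxiran-2-yl]methanol | CC(C)=CCC[C@]1(C)O[C@@H]1CO | intermediate
10 | (2S,3S)-3-methyl-3-(4-methylpent-3-en-1-yl)oxirane-2-carbaldehyde | CC(C)=CCC[C@]1(C)O[C@@H]1C=O | intermediate
11 | (6S)-3-hydroxy-6-methyl-6-(3-methylbut-2-en-1-yl)-4-{[(2R,3S)-3-methyl-3-(4-methylpent-3-en-1-yl)oxiran-2-yl]methylidene}-2-(2-methylpropanoyl)cyclohex-2-ene-1,5-dione (alkene geometry not defined, not isolated) | CC(C)=CCC[C@]1(C)O[C@@H]1C=C2C(=O)[C@](C)(CC=C(C)C)C(=O)C(C(=O)C(C)C)=C2O | intermediate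
12 | (6S)-3,5-dihydroxy-6-methyl-6-(3-methylbut-2-en-1-yl)-4-{[(2R,3S)-3-methyl-3-(4-methylpent-3-en-1-yl)oxiran-2-yl]methyl}-2-(2-methylpropanoyl)cyclohexa-2,4-dien-1-one (not isolated) | CC(C)=CCC[C@]1(C)O[C@@H]1CC2=C(O)[C@](C)(CC=C(C)C)C(=O)C(C(=O)C(C)C)=C2O | intermediate
13 | (2S,7S)-4-hydroxy-2-[(2S)-2-hydroxy-6-methylhept-5-en-2-yl]-7-methyl-7-(3-methylbut-2-en-1-yl)-5-(2-methylpropanoyl)-2,3-dihydro-1-benzofuran-6(7H)-one | CC(C)=CCC[C@](C)(O)[C@@H]1CC2=C(O1)[C@](C)(CC=C(C)C)C(=O)C(C(=O)C(C)C)=C2O | intermediate
14 | (2S,5R,7S)-2-[(2S)-2-hydroxy-6-methylhept-5-en-2-yl]-7-methyl-5,7-bis(3-methylbut-2-en-1-yl)-5-(2-methylpropanoyl)-2,3-dihydro-1-benzofuran-4,6(5H,7H)-dione | CC(C)=CCC[C@](C)(O)[C@@H]1CC2=C(O1)[C@](C)(CC=C(C)C)C(=O)[C@](CC=C(C)C)(C(=O)C(C)C)C2=O | target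

Total step count: 7. Longest linear sequence: 5 steps (1, 2, 3, 6, 7); steps 4 and 5 form the second branch, which joins at step 6.

Steps most likely to fail

Step 6. The alkylidene intermediate may close through its own carbonyl oxygen onto the epoxide (leading to a furan) or add a second molecule of 7 before hydride transfer, and a slightly acidic medium may open the epoxide at the tertiary carbon (6-endo). The fallback uses known SN2 chemistry. It sets out from 9, which is converted with I2, PPh3 and imidazole in CH2Cl2 at 0 °C into (2S,3S)-2-(iodomethyl)-3-methyl-3-(4-methylpent-3-en-1-yl)oxirane F1. The iodide alkylates 7 at C4 in a protic medium (KOH, MeOH–H2O, rt), which favours carbon over oxygen. The C-alkylated product is 12, which under the same base undergoes the 5-exo-tet epoxide opening, so the fallback comes back to the route at 13.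

Step 7. Facial discrimination at the flat C5 enolate may be poor, because methyl and prenyl on C7 differ little in size, and reversible ionisation of the new C–C bond on palladium may erode it further. The fallback gives up kinetic control and sets out from 13. Prenylation with 2, Pd(PPh3)4 and Et3N gives 14 together with the (2S,5S,7S)-C5 epimer of 14 F2, and the two diastereomers are separated by chromatography. F2 is returned to 13 by palladium-catalysed de-prenylation of the triacyl carbon (Pd(PPh3)4, morpholine, THF) and recycled; the fallback comes back to the route at 14.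

Step 1. Enantiofacial discrimination at C3 of the pyranone anion may be insufficient, and re-ionisation of the product, whose leaving group is an acidic hydroxypyranone, may lower the enantiomeric purity with time. The fallback replaces induction by resolution and sets out from 1. Prenylation with 2, Pd(PPh3)4 and Et3N gives racemic 3,6-dimethyl-3-(3-methylbut-2-en-1-yl)-2H-pyran-2,4(3H)-dione F3. F3 is resolved by preparative chromatography on a chiral stationary phase, and the (3S)-enantiomer re-enters the route as 3.

Further compounds
F1 | step 6 | (2S,3S)-2-(iodomethyl)-3-methyl-3-(4-methylpent-3-en-1-yl)oxirane | CC(C)=CCC[C@]1(C)O[C@@H]1CI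
F2 | step 7 | (2S,5S,7S)-2-[(2S)-2-hydroxy-6-methylhept-5-en-2-yl]-7-methyl-5,7-bis(3-methylbut-2-en-1-yl)-5-(2-methylpropanoyl)-2,3-dihydro-1-benzofuran-4,6(5H,7H)-dione | CC(C)=CCC[C@](C)(O)[C@@H]1CC2=C(O1)[C@](C)(CC=C(C)C)C(=O)[C@@](CC=C(C)C)(C(=O)C(C)C)C2=O
F3 | step 1 | racemic 3,6-dimethyl-3-(3-methylbut-2-en-1-yl)-2H-pyran-2,4(3H)-dione | CC1=CC(=O)C(C)(CC=C(C)C)C(=O)O1
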